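**Strategy.** The route rests on cutting pyranone ring C of the flavone unit that is attached through C4'. Its ring A carries oxygens at C5, C7 and C8a, which is a phloroglucinol nucleus, so C4–C4a and O1–C2 are disconnected to phloroglucinol and a β-keto ester. One thermal condensation forms both bonds and ring C, and no regiochemical question arises because all phloroglucinol positions are equivalent. The precursor is an ethyl aroylacetate whose aryl group already carries, through the diaryl ether oxygen, the complete second flavone (5'',7''-dimethoxy, 4'''-benzyloxy). It is made from syringaldehyde by a chalcone route and a mild malonate homologation.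

Key step: step 7

Remark: unprimed and singly primed locants denote the flavone unit built in step 7, doubly and triply primed locants the 6''-O-linked unit; phloroglucinol is assumed to be used anhydrous (dried dihydrate).

**Step 1**
Reactants: 1 syringaldehyde; 2 methyl 4-fluorobenzoate
Product: 3 methyl 4-(4-formyl-2,6-dimethoxyphenoxy)benzoate
Conditions: Cs2CO3, DMSO, 120 °C
Reagents that add atoms: none
Why: Nucleophilic aromatic substitution (SNAr): the caesium phenoxide of 1 should add para to the ester of 2 to give an ester-stabilised Meisenheimer adduct that expels fluoride, with the dipolar solvent and loose caesium ion pair offsetting the hindrance and low basicity of the phenoxide.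

**Step 2**
Reactants: 3 methyl 4-(4-formyl-2,6-dimethoxyphenoxy)benzoate
Product: 5 methyl 4-(4-hydroxy-2,6-dimethoxyphenoxy)benzoate, via aryl formate 4 (not isolated)
Conditions: mCPBA, CH2Cl2, 0 °C to rt; then K2CO3 (cat.), MeOH, rt
Reagents that add atoms: mCPBA (3-chloroperoxybenzoic acid), OOC(=O)c1cccc(Cl)c1
Why: Baeyer–Villiger oxidation of an aryl aldehyde (Dakin-type): the peracid adds to the formyl group and the ring, made migration-prone by the para aryloxy oxygen as in 3,4,5-trialkoxybenzaldehydes, should shift to oxygen to give formate 4, which carbonate-catalysed methanolysis cleaves without touching the methyl benzoate.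

**Step 3**
Reactants: 5 methyl 4-(4-hydroxy-2,6-dimethoxyphenoxy)benzoate
Product: 6 methyl 4-(3-acetyl-4-hydroxy-2,6-dimethoxyphenoxy)benzoate
Conditions: AcOH, BF3·OEt2, 85 °C; then H2O
Reagents that add atoms: acetic acid, CC(=O)O
Why: BF3-mediated Friedel–Crafts ortho-acylation of a phenol (the standard route from 3,4,5-trialkoxyphenols to 2-hydroxyacetophenones): only the trioxygenated ring is nucleophilic enough, its two positions ortho to the hydroxyl are equivalent by symmetry, and the difluoroboron chelate of the product blocks a second acylation until aqueous work-up releases 6.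

**Step 4**
Reactants: 6 methyl 4-(3-acetyl-4-hydroxy-2,6-dimethoxyphenoxy)benzoate; 7 4-(benzyloxy)benzaldehyde
Product: 8 4-(3-{(2E)-3-[4-(benzyloxy)phenyl]prop-2-enoyl}-4-hydroxy-2,6-dimethoxyphenoxy)benzoic acid
Conditions: KOH (aq.), EtOH, rt to 40 °C; then aq. HCl to pH 2
Reagents that add atoms: potassium hydroxide, [K+].[OH-] (its oxygen ends up in the carboxylic acid)
Why: Claisen–Schmidt aldol condensation: the acetyl enolate of 6 adds to the non-enolisable aldehyde 7 and E1cB dehydration under equilibrating conditions should give the E-enone, while the excess hydroxide saponifies the methyl benzoate in the same pot and delivers the acid needed in step 6.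

**Step 5**
Reactants: 8 4-(3-{(2E)-3-[4-(benzyloxy)phenyl]prop-2-enoyl}-4-hydroxy-2,6-dimethoxyphenoxy)benzoic acid
Product: 10 4-({2-[4-(benzyloxy)phenyl]-5,7-dimethoxy-4-oxo-4H-chromen-6-yl}oxy)benzoic acid, via racemic flavanone acid 9 (not isolated)
Conditions: I2 (10 mol%), DMSO, 130 °C
Reagents that add atoms: none
Why: Iodine-catalysed oxidative cyclisation of a 2'-hydroxychalcone in DMSO: oxa-Michael closure gives flavanone 9, α-iodination and loss of HI introduce the C2''–C3'' double bond, and DMSO reoxidises HI to I2; benzyl ethers, methyl ethers and the free acid are expected to survive this standard reaction.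

**Step 6**
Reactants: 10 4-({2-[4-(benzyloxy)phenyl]-5,7-dimethoxy-4-oxo-4H-chromen-6-yl}oxy)benzoic acid
Product: 13 ethyl 3-[4-({2-[4-(benzyloxy)phenyl]-5,7-dimethoxy-4-oxo-4H-chromen-6-yl}oxy)phenyl]-3-oxopropanoate, via acyl imidazolide 11 (not isolated), via acylmalonate half ester 12 (not isolated)
Conditions: CDI, THF/DMF, rt to 40 °C; then KO2CCH2CO2Et, MgCl2, Et3N, MeCN, rt to 50 °C; then 1 M HCl
Reagents that add atoms: potassium ethyl malonate (KO2CCH2CO2Et), [K+].[O-]C(=O)CC(=O)OCC; 1,1'-carbonyldiimidazole, O=C(n1ccnc1)n1ccnc1 (its atoms are retained only in intermediate 11)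
Why: Masamune-type homologation: imidazolide 11 C-acylates the magnesium enolate of the malonate half ester and the resulting acylmalonic acid 12 decarboxylates on acidification, so the β-keto ester forms under near-neutral conditions that cannot open or add to the base-sensitive chromone.

**Step 7**
Reactants: 13 ethyl 3-[4-({2-[4-(benzyloxy)phenyl]-5,7-dimethoxy-4-oxo-4H-chromen-6-yl}oxy)phenyl]-3-oxopropanoate; 14 phloroglucinol
Product: 18 2-[4-({2-[4-(benzyloxy)phenyl]-5,7-dimethoxy-4-oxo-4H-chromen-6-yl}oxy)phenyl]-5,7-dihydroxy-4H-chromen-4-one, via aroylketene 15 (not isolated), via trihydroxyphenyl diketone 16 (not isolated), via cyclic hemiketal 17 (not isolated)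
Conditions: 14 (3 equiv, dried), neat melt, N2 stream, 240–250 °C
Reagents that add atoms: none
Why: This is the Mentzer thermal pyrone synthesis, the chromone-forming counterpart of the acid-catalysed Pechmann reaction: above about 200 °C keto ester 13 should lose ethanol to give aroylketene 15, whose ketene carbon is attacked by a nuclear carbon of 14 (C-acylation, forming C4–C4a) to give diketone 16. An ortho hydroxyl of 16 then adds to the aryl ketone carbonyl in a 6-exo-trig closure (forming O1–C2 and ring C) to hemiketal 17, which loses water to the aromatic pyranone 18. No stereocentre remains, since the hemiketal carbon of 17 becomes planar on dehydration. The step needs chromone rather than coumarin closure and a single annulation: acid-free heating disfavours attack of the ring carbon on the aryl ketone (the Pechmann mode), the threefold symmetry of 14 makes every nuclear position and every hydroxyl equivalent so only one regioisomer can form, and the carbonyl-deactivated ring A of 18 together with the excess of 14 should suppress a second acylation. The chromone, methyl ethers, diaryl ether and benzyl ether of 13 carry no protic or thermally labile function and should pass through the short melt unchanged.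

**Step 8**
Reactants: 18 2-[4-({2-[4-(benzyloxy)phenyl]-5,7-dimethoxy-4-oxo-4H-chromen-6-yl}oxy)phenyl]-5,7-dihydroxy-4H-chromen-4-one
Product: 19 2-[4-({2-[4-(benzyloxy)phenyl]-5,7-dimethoxy-4-oxo-4H-chromen-6-yl}oxy)phenyl]-5-hydroxy-7-methoxy-4H-chromen-4-one
Conditions: MeI (1.1 equiv), K2CO3, DMF, rt
Reagents that add atoms: iodomethane, CI
Why: Williamson O-methylation: the 7-hydroxyl is the most acidic and the only non-chelated phenol, whereas the 5-hydroxyl is held in a hydrogen bond to the C4 carbonyl, so a slight excess of MeI under carbonate should alkylate O7 alone.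

**Step 9**
Reactants: 19 2-[4-({2-[4-(benzyloxy)phenyl]-5,7-dimethoxy-4-oxo-4H-chromen-6-yl}oxy)phenyl]-5-hydroxy-7-methoxy-4H-chromen-4-one
Product: 20 5-hydroxy-2-(4-{[5-hydroxy-2-(4-hydroxyphenyl)-7-methoxy-4-oxo-4H-chromen-6-yl]oxy}phenyl)-7-methoxy-4H-chromen-4-one (CNP0251572.0)
Conditions: BCl3 (8 equiv), pentamethylbenzene (5 equiv), CH2Cl2, −78 °C to rt; then MeOH, aq. HCl
Reagents that add atoms: none
Why: Lewis-acid ether cleavage: BCl3 chelates between the C4'' carbonyl and the peri 5''-methoxy oxygen and chloride removes that methyl group, the benzyl ether is cleaved with pentamethylbenzene trapping the benzyl cation before it can alkylate the electron-rich ring A, and the non-chelated 7- and 7''-methyl ethers and the diaryl ether are not attacked by BCl3 at or below room temperature.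

**Compound list**
1 | syringaldehyde (4-hydroxy-3,5-dimethoxybenzaldehyde) | COc1cc(C=O)cc(OC)c1O | starting material
2 | methyl 4-fluorobenzoate | COC(=O)c1ccc(F)cc1 | starting material
3 | methyl 4-(4-formyl-2,6-dimethoxyphenoxy)benzoate | COC(=O)c1ccc(Oc2c(OC)cc(C=O)cc2OC)cc1 | intermediate
4 | methyl 4-[4-(formyloxy)-2,6-dimethoxyphenoxy]benzoate (aryl formate) | COC(=O)c1ccc(Oc2c(OC)cc(OC=O)cc2OC)cc1 | intermediate (not isolated)
5 | methyl 4-(4-hydroxy-2,6-dimethoxyphenoxy)benzoate | COC(=O)c1ccc(Oc2c(OC)cc(O)cc2OC)cc1 | intermediate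
6 | methyl 4-(3-acetyl-4-hydroxy-2,6-dimethoxyphenoxy)benzoate | COC(=O)c1ccc(Oc2c(OC)cc(O)c(C(C)=O)c2OC)cc1 | intermediate
7 | 4-(benzyloxy)benzaldehyde | O=Cc1ccc(OCc2ccccc2)cc1 | starting material
8 | 4-(3-{(2E)-3-[4-(benzyloxy)phenyl]prop-2-enoyl}-4-hydroxy-2,6-dimethoxyphenoxy)benzoic acid (E-chalcone acid) | OC(=O)c1ccc(Oc2c(OC)cc(O)c(C(=O)/C=C/c3ccc(OCc4ccccc4)cc3)c2OC)cc1 | intermediate
9 | 4-({2-[4-(benzyloxy)phenyl]-5,7-dimethoxy-4-oxochroman-6-yl}oxy)benzoic acid (flavanone acid, racemic at C2) | OC(=O)c1ccc(Oc2c(OC)cc3OC(c4ccc(OCc5ccccc5)cc4)CC(=O)c3c2OC)cc1 | intermediate (not isolated)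
10 | 4-({2-[4-(benzyloxy)phenyl]-5,7-dimethoxy-4-oxo-4H-chromen-6-yl}oxy)benzoic acid | OC(=O)c1ccc(Oc2c(OC)cc3oc(-c4ccc(OCc5ccccc5)cc4)cc(=O)c3c2OC)cc1 | intermediate
11 | 1-[4-({2-[4-(benzyloxy)phenyl]-5,7-dimethoxy-4-oxo-4H-chromen-6-yl}oxy)benzoyl]imidazole (acyl imidazolide) | O=C(c1ccc(Oc2c(OC)cc3oc(-c4ccc(OCc5ccccc5)cc4)cc(=O)c3c2OC)cc1)n1ccnc1 | intermediate (not isolated)
12 | 2-(ethoxycarbonyl)-3-[4-({2-[4-(benzyloxy)phenyl]-5,7-dimethoxy-4-oxo-4H-chromen-6-yl}oxy)phenyl]-3-oxopropanoic acid (acylmalonate half ester, configurationally labile) | CCOC(=O)C(C(=O)O)C(=O)c1ccc(Oc2c(OC)cc3oc(-c4ccc(OCc5ccccc5)cc4)cc(=O)c3c2OC)cc1 | intermediate (not isolated)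
13 | ethyl 3-[4-({2-[4-(benzyloxy)phenyl]-5,7-dimethoxy-4-oxo-4H-chromen-6-yl}oxy)phenyl]-3-oxopropanoate | CCOC(=O)CC(=O)c1ccc(Oc2c(OC)cc3oc(-c4ccc(OCc5ccccc5)cc4)cc(=O)c3c2OC)cc1 | intermediate (key-step precursor)
14 | phloroglucinol (benzene-1,3,5-triol) | Oc1cc(O)cc(O)c1 | starting material
15 | 3-[4-({2-[4-(benzyloxy)phenyl]-5,7-dimethoxy-4-oxo-4H-chromen-6-yl}oxy)phenyl]-3-oxoprop-1-en-1-one (aroylketene) | O=C=CC(=O)c1ccc(Oc2c(OC)cc3oc(-c4ccc(OCc5ccccc5)cc4)cc(=O)c3c2OC)cc1 | intermediate (not isolated)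
16 | 1-[4-({2-[4-(benzyloxy)phenyl]-5,7-dimethoxy-4-oxo-4H-chromen-6-yl}oxy)phenyl]-3-(2,4,6-trihydroxyphenyl)propane-1,3-dione | O=C(CC(=O)c1c(O)cc(O)cc1O)c1ccc(Oc2c(OC)cc3oc(-c4ccc(OCc5ccccc5)cc4)cc(=O)c3c2OC)cc1 | intermediate (not isolated)
17 | 2-[4-({2-[4-(benzyloxy)phenyl]-5,7-dimethoxy-4-oxo-4H-chromen-6-yl}oxy)phenyl]-2,5,7-trihydroxychroman-4-one (cyclic hemiketal, racemic at C2) | Oc1cc(O)c2C(=O)CC(O)(c3ccc(Oc4c(OC)cc5oc(-c6ccc(OCc7ccccc7)cc6)cc(=O)c5c4OC)cc3)Oc2c1 | intermediate (not isolated)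
18 | 2-[4-({2-[4-(benzyloxy)phenyl]-5,7-dimethoxy-4-oxo-4H-chromen-6-yl}oxy)phenyl]-5,7-dihydroxy-4H-chromen-4-one | Oc1cc(O)c2c(=O)cc(-c3ccc(Oc4c(OC)cc5oc(-c6ccc(OCc7ccccc7)cc6)cc(=O)c5c4OC)cc3)oc2c1 | intermediate (key-step product)
19 | 2-[4-({2-[4-(benzyloxy)phenyl]-5,7-dimethoxy-4-oxo-4H-chromen-6-yl}oxy)phenyl]-5-hydroxy-7-methoxy-4H-chromen-4-one | COc1cc(O)c2c(=O)cc(-c3ccc(Oc4c(OC)cc5oc(-c6ccc(OCc7ccccc7)cc6)cc(=O)c5c4OC)cc3)oc2c1 | intermediate
20 | 5-hydroxy-2-(4-{[5-hydroxy-2-(4-hydroxyphenyl)-7-methoxy-4-oxo-4H-chromen-6-yl]oxy}phenyl)-7-methoxy-4H-chromen-4-one (CNP0251572.0; no stereocentres) | COc1cc(O)c2c(=O)cc(-c3ccc(Oc4c(OC)cc5oc(-c6ccc(O)cc6)cc(=O)c5c4O)cc3)oc2c1 | target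

**Total step count:** 9
**Longest linear sequence:** 9 steps (1 and 2 to 20)

**Steps most likely to fail**

Risk 1, step 7 (thermal annulation). In the melt the aroylketene may dimerise or decompose faster than it C-acylates phloroglucinol. The benzyl ether may be lost thermally, or closure may go partly in the Pechmann sense. The fallback builds the same ring C by a Baker–Venkataraman sequence, sets out from acid 10 and returns to the route at target 20:
- Acid 10 is esterified (EDC·HCl, DMAP, CH2Cl2) with commercial 2'-hydroxy-4',6'-dimethoxyacetophenone to give 2-acetyl-3,5-dimethoxyphenyl 4-({2-[4-(benzyloxy)phenyl]-5,7-dimethoxy-4-oxo-4H-chromen-6-yl}oxy)benzoate F1.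
- Base-induced O-to-C acyl transfer (KOtBu, THF, 0 °C to rt) gives 1-(2-hydroxy-4,6-dimethoxyphenyl)-3-[4-({2-[4-(benzyloxy)phenyl]-5,7-dimethoxy-4-oxo-4H-chromen-6-yl}oxy)phenyl]propane-1,3-dione F2.
- Acid-catalysed cyclodehydration (p-TsOH, toluene, reflux) gives 2-[4-({2-[4-(benzyloxy)phenyl]-5,7-dimethoxy-4-oxo-4H-chromen-6-yl}oxy)phenyl]-5,7-dimethoxy-4H-chromen-4-one F3.
- BCl3 with pentamethylbenzene, as in step 9, then removes both chelated peri methyl groups (O5 and O5'') and the benzyl group and leaves the 7- and 7''-methyl ethers, giving 20 directly.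

Risk 2, step 1 (diaryl ether formation). Addition of the hindered, weakly nucleophilic phenoxide to the only moderately activated fluoroarene may be too slow, so that O-demethylation of the methyl ester by phenoxide competes at the temperature required. The fallback leaves the addition–elimination manifold for a copper-catalysed Ullmann-type C–O coupling, which does not depend on Meisenheimer stabilisation and is suited to di-ortho-substituted phenols. It sets out from 1, uses methyl 4-iodobenzoate with CuI, picolinic acid and K3PO4 in DMSO at 90 °C, and returns at 3; no new compound is made (F0).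

Risk 3, step 2 (aldehyde to phenol). Hydride may migrate in place of the aryl group in the peracid adduct, because the twisted para oxygen donates only weakly, so the aldehyde is over-oxidised to the carboxylic acid. The fallback avoids the aldehyde, sets out from 2 and returns at 5:
- SNAr of commercial 4-bromo-2,6-dimethoxyphenol on 2 (Cs2CO3, DMSO, 120 °C) gives methyl 4-(4-bromo-2,6-dimethoxyphenoxy)benzoate F4.
- Miyaura borylation (bis(pinacolato)diboron, Pd(dppf)Cl2, KOAc, dioxane, 90 °C) gives methyl 4-[2,6-dimethoxy-4-(4,4,5,5-tetramethyl-1,3,2-dioxaborolan-2-yl)phenoxy]benzoate F5.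
- Oxidation of the C–B bond (H2O2, aq. NaHCO3, THF, 0 °C) gives phenol 5.

**Further compounds**
F1 | step 7 | 2-acetyl-3,5-dimethoxyphenyl 4-({2-[4-(benzyloxy)phenyl]-5,7-dimethoxy-4-oxo-4H-chromen-6-yl}oxy)benzoate | COc1cc(OC)c(C(C)=O)c(OC(=O)c2ccc(Oc3c(OC)cc4oc(-c5ccc(OCc6ccccc6)cc5)cc(=O)c4c3OC)cc2)c1
F2 | step 7 | 1-(2-hydroxy-4,6-dimethoxyphenyl)-3-[4-({2-[4-(benzyloxy)phenyl]-5,7-dimethoxy-4-oxo-4H-chromen-6-yl}oxy)phenyl]propane-1,3-dione | COc1cc(O)c(C(=O)CC(=O)c2ccc(Oc3c(OC)cc4oc(-c5ccc(OCc6ccccc6)cc5)cc(=O)c4c3OC)cc2)c(OC)c1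
F3 | step 7 | 2-[4-({2-[4-(benzyloxy)phenyl]-5,7-dimethoxy-4-oxo-4H-chromen-6-yl}oxy)phenyl]-5,7-dimethoxy-4H-chromen-4-one | COc1cc(OC)c2c(=O)cc(-c3ccc(Oc4c(OC)cc5oc(-c6ccc(OCc7ccccc7)cc6)cc(=O)c5c4OC)cc3)oc2c1
F0 | step 1 | none | none
F4 | step 2 | methyl 4-(4-bromo-2,6-dimethoxyphenoxy)benzoate | COC(=O)c1ccc(Oc2c(OC)cc(Br)cc2OC)cc1
F5 | step 2 | methyl 4-[2,6-dimethoxy-4-(4,4,5,5-tetramethyl-1,3,2-dioxaborolan-2-yl)phenoxy]benzoate | COC(=O)c1ccc(Oc2c(OC)cc(B3OC(C)(C)C(C)(C)O3)cc2OC)cc1
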